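**Retrosynthetic overview**

1. The last bond cut is C4–O of the upper flavan (the unit with the free 5-OH) to O4'' of the lower unit. The strategy rests on the upper unit's C5(OH)–C4a–C4(O) array across ring A and ring C: it is the alcohol adduct of an o-quinone methide (C5=O, C4a=C4), whereas the lower unit has 5-OMe and can only be the alcohol partner.
2. Both halves trace back to one (S)-5,6,7-trimethoxyflavanone. The lower half needs reduction and C4 inversion to the (2S,4R)-4-ol; the upper half needs 5-O-demethylation, Boc carbonate formation and reduction to a 5-(Boc-oxy)flavan-4-ol that releases the methide under base.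
3. The flavanone is cut at C2–phenyl to 5,6,7-trimethoxychromone and phenylboronic acid (one catalytic asymmetric conjugate arylation sets both C2 centres). The chromone comes from 3,4,5-trimethoxyphenol by ortho-acetylation and enaminone cyclisation.
4. Ring order: ring A is bought, the pyranone ring C is closed once at the chromone stage and serves both halves, and the final union closes no ring.

Key step: step 11

Assumption: the (R) antipode of the pyridine-oxazoline ligand is taken to give the 2S flavanone, by analogy with the known facial sense of the (S) ligand in β-aryl ketone formation; the configuration of 6 is to be checked by CD against natural (2S)-flavanones and the ligand antipode exchanged if the sense is the reverse.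

Remark: flavan numbering is used throughout (O1, C2, C3, C4, C4a, C5–C8, C8a); the lower unit carries double primes.

**Route**

Step 1
Reactants: 1 3,4,5-trimethoxyphenol
Product: 2 1-(6-hydroxy-2,3,4-trimethoxyphenyl)ethanone (2'-hydroxy-4',5',6'-trimethoxyacetophenone)
Conditions: AcOH, BF3·OEt2, 90 °C; then aq. NaOAc
Reagents that add atoms: acetic acid, CC(=O)O
Why: Friedel–Crafts C-acylation of the phenol can only occur ortho to the hydroxyl, because the para carbon carries OMe and the two ortho carbons are equivalent, and the new ketone deactivates the ring against a second acylation.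

Step 2
Reactants: 2 1-(6-hydroxy-2,3,4-trimethoxyphenyl)ethanone
Product: 3 (E)-3-(dimethylamino)-1-(6-hydroxy-2,3,4-trimethoxyphenyl)prop-2-en-1-one
Conditions: Me2NCH(OMe)2 (1.5 equiv), toluene, 95 °C
Reagents that add atoms: N,N-dimethylformamide dimethyl acetal, COC(OC)N(C)C
Why: Condensation of the acetyl methyl group with the amide acetal gives the vinylogous amide (enaminone formation), the E isomer being the thermodynamic one.

Step 3
Reactants: 3 (E)-3-(dimethylamino)-1-(6-hydroxy-2,3,4-trimethoxyphenyl)prop-2-en-1-one
Product: 4 5,6,7-trimethoxychromone
Conditions: conc. HCl, CH2Cl2, 40 °C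
Reagents that add atoms: none
Why: Acid-promoted addition of the phenolic oxygen to the enaminone β-carbon followed by loss of dimethylamine (oxa-Michael addition–elimination) closes the pyranone ring.

Step 4
Reactants: 4 5,6,7-trimethoxychromone; 5 phenylboronic acid
Product: 6 (S)-5,6,7-trimethoxyflavanone
Conditions: Pd(OCOCF3)2 (5 mol%), (R)-t-BuPyOx [(R)-4-tert-butyl-2-(pyridin-2-yl)-4,5-dihydrooxazole] (6 mol%), NH4PF6 (30 mol%), H2O (5 equiv), ClCH2CH2Cl, 60 °C
Reagents that add atoms: none
Why: Asymmetric conjugate arylation catalysed by divalent palladium: the cationic arylpalladium–pyridine-oxazoline complex formed by transmetalation adds across C2=C3 on the face chosen by the ligand, and protonolysis of the palladium enolate by water gives the flavanone with C2 set as S under non-basic conditions that do not open the ring.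

Step 5
Reactants: 6 (S)-5,6,7-trimethoxyflavanone
Product: 7 (2S,4S)-5,6,7-trimethoxyflavan-4-ol (2,4-cis)
Conditions: NaBH4, MeOH–THF, −20 → 0 °C; pH 7 buffer
Reagents that add atoms: none
Why: Substrate-controlled hydride reduction in which hydride enters pseudo-axially on the half-chair that holds the 2-phenyl group equatorial, so the new hydroxyl is equatorial and cis to phenyl (4S).

Step 6
Reactants: 7 (2S,4S)-5,6,7-trimethoxyflavan-4-ol
Product: 8 (2S,4R)-5,6,7-trimethoxyflavan-4-yl 4-nitrobenzoate (2,4-trans)
Conditions: PPh3, DIAD, 4-nitrobenzoic acid, THF, −20 → 0 °C; chromatography on Et3N-deactivated silica, used without storage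
Reagents that add atoms: 4-nitrobenzoic acid, O=C(O)c1ccc(cc1)[N+](=O)[O-]
Why: Mitsunobu inversion, in which the carboxylate displaces the oxyphosphonium group with inversion at C4 to give 4R; if the electron-rich benzylic centre ionises instead, pseudo-axial capture anti to the 2-phenyl group leads to the same trans ester.

Step 7
Reactants: 8 (2S,4R)-5,6,7-trimethoxyflavan-4-yl 4-nitrobenzoate
Product: 9 (2S,4R)-5,6,7-trimethoxyflavan-4-ol (2,4-trans)
Conditions: LiOH, THF–H2O, 0 °C; extraction without acidification
Reagents that add atoms: none
Why: Saponification by acyl–oxygen cleavage keeps the C4 configuration, and an alcohol-free medium is chosen so that any competing ionisation of this very labile benzylic ester can only return the alcohol, not a 4-alkyl ether.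

Step 8
Reactants: 6 (S)-5,6,7-trimethoxyflavanone
Product: 10 (S)-5-hydroxy-6,7-dimethoxyflavanone
Conditions: BCl3 (1.2 equiv), CH2Cl2, −78 → −20 °C; aq. NaHCO3
Reagents that add atoms: none
Why: Chelation-directed ether cleavage, in which boron bridges the C4 carbonyl oxygen and the peri 5-methoxy oxygen so that chloride removes only that methyl group, while the low temperature and limited reagent spare the 6- and 7-methoxy groups and the C2 centre.

Step 9
Reactants: 10 (S)-5-hydroxy-6,7-dimethoxyflavanone
Product: 11 (S)-5-(tert-butoxycarbonyloxy)-6,7-dimethoxyflavanone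
Conditions: Boc2O (1.5 equiv), DMAP (10 mol%), CH2Cl2, 0 °C → rt
Reagents that add atoms: di-tert-butyl dicarbonate, CC(C)(C)OC(=O)OC(=O)OC(C)(C)C
Why: DMAP-catalysed O-acylation of the phenol gives the aryl tert-butyl carbonate, with no base strong enough to trigger retro-oxa-Michael opening of the flavanone.

Step 10
Reactants: 11 (S)-5-(tert-butoxycarbonyloxy)-6,7-dimethoxyflavanone
Product: 12 (2S,4S)-5-(tert-butoxycarbonyloxy)-6,7-dimethoxyflavan-4-ol (2,4-cis expected as major epimer; the C4 configuration is erased in step 11)
Conditions: BH3·THF, THF, 0 °C → rt; MeOH quench, pH 7 buffer; kept acid-free and used promptly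
Reagents that add atoms: none
Why: Electrophilic borane reduction of the ketone proceeds through an alkoxyborane and never a free alkoxide, so the peri carbonate should not migrate before the key step; pseudo-axial hydride delivery should favour the cis alcohol.

Step 11
Reactants: 12 (2S,4S)-5-(tert-butoxycarbonyloxy)-6,7-dimethoxyflavan-4-ol; 9 (2S,4R)-5,6,7-trimethoxyflavan-4-ol (3 equiv)
Product: 15 beilschmieflavonoid B, via C4 carbonate phenoxide 13 (not isolated), via o-quinone methide 14 (not isolated)
Conditions: THF, −78 °C; t-BuMgCl (1.0 equiv per hydroxyl), −78 → −20 °C; pH 7 phosphate buffer; excess 9 recovered by chromatography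
Reagents that add atoms: none
Why: Proposed new method: t-BuMgCl deprotonates both secondary alcohols; the C4 alkoxide of 12 attacks the peri carbonate through a six-membered tetrahedral intermediate and moves the Boc group from O5 to O4 to give phenoxide 13, whose O5 lone pair expels tert-butyl carbonate from C4 to form the ring-locked o-quinone methide 14 (C5=O, C4a=C4), and the magnesium alkoxide of 9 adds to C4 in an oxa-Michael addition that rearomatises ring A to the 5-phenoxide, protonated on work-up. The closest known reaction type is the base-triggered carbonate-migration route to o-quinone methides from o-(Boc-oxy)benzyl alcohols with capture by Grignard reagents, hydride or enol ethers, combined with the known conjugate addition of alcohols to o-quinone methides; capture of a chroman-fused methide by a hindered secondary alkoxide is untested. No ring is closed; the only new bond is C4–O4''. The new C4 stereocentre is controlled by C2: the alkoxide enters pseudo-axially on the half-chair, anti to the pseudo-equatorial 2-phenyl group, and because the addition is reversible through the phenoxide, the 2,4-trans ether, which also avoids peri strain with O5, should accumulate, so either C4 epimer of 12 converges on 4R. The step needs cross-selectivity, which is secured because under base only the Boc-bearing partner can become an electrophile, while 9 (5-OMe, no leaving group) keeps its C4''–O bond and therefore its 4R configuration, and homo-coupling is excluded for the same reason. The C3 methylene points away from the C5 carbonyl, which blocks the 1,5-hydrogen shift to a vinylphenol, and low temperature, the weakly basic carbonate leaving group and excess 9 are meant to suppress loss of a C3 proton (flav-3-ene) and capture by tert-butoxide.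

**Compound list**

1 | 3,4,5-trimethoxyphenol | COc1cc(O)cc(OC)c1OC | starting material
2 | 1-(6-hydroxy-2,3,4-trimethoxyphenyl)ethanone | CC(=O)c1c(O)cc(OC)c(OC)c1OC | intermediate
3 | (E)-3-(dimethylamino)-1-(6-hydroxy-2,3,4-trimethoxyphenyl)prop-2-en-1-one | CN(C)/C=C/C(=O)c1c(O)cc(OC)c(OC)c1OC | intermediate
4 | 5,6,7-trimethoxychromone | COc1cc2occc(=O)c2c(OC)c1OC | intermediate
5 | phenylboronic acid | OB(O)c1ccccc1 | starting material
6 | (S)-5,6,7-trimethoxyflavanone | COc1cc2c(c(OC)c1OC)C(=O)C[C@@H](c1ccccc1)O2 | intermediate
7 | (2S,4S)-5,6,7-trimethoxyflavan-4-ol | COc1cc2c(c(OC)c1OC)[C@@H](O)C[C@@H](c1ccccc1)O2 | intermediate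
8 | (2S,4R)-5,6,7-trimethoxyflavan-4-yl 4-nitrobenzoate | COc1cc2c(c(OC)c1OC)[C@H](OC(=O)c1ccc(cc1)[N+](=O)[O-])C[C@@H](c1ccccc1)O2 | intermediate
9 | (2S,4R)-5,6,7-trimethoxyflavan-4-ol | COc1cc2c(c(OC)c1OC)[C@H](O)C[C@@H](c1ccccc1)O2 | intermediate
10 | (S)-5-hydroxy-6,7-dimethoxyflavanone | COc1cc2c(c(O)c1OC)C(=O)C[C@@H](c1ccccc1)O2 | intermediate
11 | (S)-5-(tert-butoxycarbonyloxy)-6,7-dimethoxyflavanone | COc1cc2c(c(OC(=O)OC(C)(C)C)c1OC)C(=O)C[C@@H](c1ccccc1)O2 | intermediate
12 | (2S,4S)-5-(tert-butoxycarbonyloxy)-6,7-dimethoxyflavan-4-ol | COc1cc2c(c(OC(=O)OC(C)(C)C)c1OC)[C@@H](O)C[C@@H](c1ccccc1)O2 | intermediate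
13 | chloromagnesium (2S,4S)-4-(tert-butoxycarbonyloxy)-6,7-dimethoxyflavan-5-olate | COc1cc2c(c([O-])c1OC)[C@@H](OC(=O)OC(C)(C)C)C[C@@H](c1ccccc1)O2.[Mg+2].[Cl-] | intermediate
14 | (S)-6,7-dimethoxy-2-phenyl-2,3-dihydrochromen-5-one (o-quinone methide, C5=O, C4a=C4) | O=C1C(OC)=C(OC)C=C2O[C@H](c3ccccc3)CC=C12 | intermediate
15 | beilschmieflavonoid B, (2S,4R)-5-hydroxy-6,7-dimethoxyflavan-4-yl (2S,4R)-5,6,7-trimethoxyflavan-4-yl ether | COc1cc2c(c(O)c1OC)[C@H](O[C@@H]1C[C@@H](c3ccccc3)Oc3cc(OC)c(OC)c(OC)c31)C[C@@H](c1ccccc1)O2 | target

**Count**

Total steps: 11. Longest linear sequence: 8 (steps 1–4, 8–10 and 11; the branch through steps 5–7 is of equal length).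

**Steps most likely to fail**

Step 11. The magnesium alkoxide may fail to intercept the methide: the sequence could stall at the migrated carbonate, lose a C3 proton to give the flav-3-ene, or be diverted by tert-butoxide capture. The fallback makes the same C4–O bond from a sulfone-type methide precursor, using the known base-induced generation of o-quinone methides from 2-(1-sulfonylalkyl)phenols and their capture by heteroatom nucleophiles. It sets out from 10: NaBH4 in THF–EtOH at 0 °C should give (2S,4S)-5-hydroxy-6,7-dimethoxyflavan-4-ol F1. p-Toluenesulfinic acid in CH2Cl2 at room temperature should then replace the benzylic hydroxyl through the stabilised C4 cation, trans to the 2-phenyl group, to give (2S,4R)-6,7-dimethoxy-4-(p-tolylsulfonyl)flavan-5-ol F2, a storable latent methide. Treating F2 with excess 9 and Cs2CO3 in THF (or with the sodium alkoxide of 9 preformed with NaH) should expel sulfinate, regenerate 14 and give the ether by conjugate addition, coming back to the route at 15.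

Step 6. The electron-rich benzylic oxyphosphonium may ionise, leading to elimination towards the flav-3-ene or to incomplete inversion, and the ester may solvolyse during isolation. The fallback replaces activation and displacement by a thermodynamically driven epimerisation of known type (acid-catalysed C4 exchange of 5-oxygenated flavan-4-ols). It sets out from 7: stirring it dilute in THF–water with catalytic pyridinium p-toluenesulfonate should let the C4 hydroxyl exchange through the benzylic cation. Water should re-add pseudo-axially and the pseudo-axial 4-OH relieves peri strain with the 5-OMe, so the trans epimer should predominate; it is separated from residual 7, which is recycled. No new compound is made and the fallback comes back to the route at 9, bypassing 8.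

Step 4. The electron-rich chromone with its peri 5-methoxy group may be a sluggish acceptor, or the facial control may be insufficient. The fallback builds the C2 centre by the classical chalcone route and separates enantiomers. It sets out from 2: Claisen–Schmidt condensation with benzaldehyde (KOH, EtOH, rt) should give (E)-1-(6-hydroxy-2,3,4-trimethoxyphenyl)-3-phenylprop-2-en-1-one F3. Oxa-Michael ring closure (NaOAc, EtOH, reflux) should give racemic 5,6,7-trimethoxyflavanone F4. Preparative HPLC on a chiral stationary phase delivers the S enantiomer, coming back to the route at 6, and (R)-5,6,7-trimethoxyflavanone F5, which can be re-equilibrated to F4 with base through F3.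

**Further compounds**

F1 | step 11 | (2S,4S)-5-hydroxy-6,7-dimethoxyflavan-4-ol | COc1cc2c(c(O)c1OC)[C@@H](O)C[C@@H](c1ccccc1)O2
F2 | step 11 | (2S,4R)-6,7-dimethoxy-4-(p-tolylsulfonyl)flavan-5-ol | COc1cc2c(c(O)c1OC)[C@H](S(=O)(=O)c1ccc(C)cc1)C[C@@H](c1ccccc1)O2
F0 | step 6 | none | none
F3 | step 4 | (E)-1-(6-hydroxy-2,3,4-trimethoxyphenyl)-3-phenylprop-2-en-1-one | O=C(/C=C/c1ccccc1)c1c(O)cc(OC)c(OC)c1OC
F4 | step 4 | racemic 5,6,7-trimethoxyflavanone | COc1cc2c(c(OC)c1OC)C(=O)CC(c1ccccc1)O2
F5 | step 4 | (R)-5,6,7-trimethoxyflavanone | COc1cc2c(c(OC)c1OC)C(=O)C[C@H](c1ccccc1)O2
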